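**Assumption:** the enantiomer of the triazolium catalyst in step 5 is taken to be the one that delivers the (2S) series; both are equally available, and the sense of induction is checked on the first run.

## Retrosynthetic overview

1. Target ⇐ global hydrogenolysis of a pentabenzyl triol ester ⇐ face-selective OsO4 dihydroxylation of a 3-methylidene tetralin ⇐ methylenation of a 3-tetralone (sets C3).
2. Ring B (the only ring made; rings A and C are bought) ⇐ intramolecular Friedel–Crafts alkylation forming C1–C8a from an acyclic benzylic chloride (sets C1).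
3. Key C2–C3 bond ⇐ carbene-catalysed cross-benzoin: the acyl anion equivalent of an arylacetaldehyde adds to the keto carbon of a racemising β-chloro α-keto ester (dynamic kinetic resolution; sets C2).
4. Keto ester ⇐ Darzens reaction of 3,4,5-tris(benzyloxy)benzaldehyde with benzyl dichloroacetate; aldehyde ⇐ eugenol (benzylation, ozonolysis).

Ring A is the methoxy/hydroxy benzo ring, ring B the new carbocycle, ring C the pendant trioxygenated phenyl. Tetralin numbering is used: C1 carries ring C, C2 the OH and carboxyl, C3 the OH and CH2OH, C4 is CH2.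

## Route

Step 1
Reactants: 1 dichloroacetyl chloride
Product: 2 benzyl 2,2-dichloroacetate
Conditions: BnOH, pyridine, CH2Cl2, 0 → 23 °C
Reagents that add atoms: benzyl alcohol, OCc1ccccc1
Why: Simple acylation of an alcohol by an acid chloride (Schotten–Baumann type), giving the benzyl ester so that the carboxyl is freed in the final hydrogenolysis; no stereocentre.

Step 2
Reactants: 2 benzyl 2,2-dichloroacetate; 3 3,4,5-tris(benzyloxy)benzaldehyde
Product: 5 benzyl 3-chloro-2-oxo-3-[3,4,5-tris(benzyloxy)phenyl]propanoate (racemic), via chloroglycidic ester 4 (not isolated)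
Conditions: KOt-Bu, THF, −78 → 0 °C; then 23 °C, 1 h
Reagents that add atoms: none
Why: Darzens condensation of the dichloroacetate enolate with the non-enolisable aldehyde gives the α-chloroglycidic ester, which opens at the electron-rich benzylic carbon with a 1,2-chloride shift to the β-chloro α-keto ester; the product is racemic and configurationally labile by design.

Step 3
Reactants: 6 eugenol
Product: 7 1-(benzyloxy)-2-methoxy-4-(prop-2-en-1-yl)benzene
Conditions: BnBr, K2CO3, acetone, 56 °C
Reagents that add atoms: benzyl bromide, BrCc1ccccc1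
Why: Williamson ether synthesis on the phenol; the benzyl ether also makes the position para to OMe the preferred site for the later ring closure.

Step 4
Reactants: 7 1-(benzyloxy)-2-methoxy-4-(prop-2-en-1-yl)benzene
Product: 9 2-[4-(benzyloxy)-3-methoxyphenyl]acetaldehyde, via ozonide 8 (not isolated)
Conditions: O3, CH2Cl2, −78 °C (Sudan Red end point); then PPh3, −78 → 23 °C; used crude
Reagents that add atoms: ozone, [O-][O+]=O
Why: Ozonolysis with reductive work-up (Criegee mechanism) cleaves the terminal alkene much faster than the dialkoxyarene and gives the arylacetaldehyde, which is used at once because it self-condenses on storage.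

Step 5
Reactants: 5 benzyl 3-chloro-2-oxo-3-[3,4,5-tris(benzyloxy)phenyl]propanoate (racemic); 9 2-[4-(benzyloxy)-3-methoxyphenyl]acetaldehyde
Product: 10 benzyl (2S,3S)-2-{[4-(benzyloxy)-3-methoxyphenyl]acetyl}-3-chloro-2-hydroxy-3-[3,4,5-tris(benzyloxy)phenyl]propanoate
Conditions: cis-2-(pentafluorophenyl)-5a,10b-dihydro-4H,6H-indeno[2,1-b][1,2,4]triazolo[4,3-d][1,4]oxazin-2-ium tetrafluoroborate (15 mol %) of the handedness that gives (2S,3S)-10, i-Pr2NEt (1 equiv), 4 Å MS, CH2Cl2, 0 °C, slow addition of 9 (1.5 equiv)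
Reagents that add atoms: none
Why: Proposed new method: the carbene turns 9 into a nucleophilic Breslow intermediate (acyl anion equivalent) that adds to the highly electrophilic keto carbon of 5 faster than to a second aldehyde, while 5 racemises through its enol so that one enantiomer is consumed (dynamic kinetic resolution); the catalyst fixes the ketone face (C2, S) and attack anti to the C–Cl bond (Felkin–Anh) fixes C3; the closest known reaction type is the triazolium-carbene-catalysed enantioselective cross-benzoin of aldehydes with α-keto esters, including dynamic kinetic versions on β-halo α-keto esters, and the new element is the enolisable arylacetaldehyde donor.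

Step 6
Reactants: 10 benzyl (2S,3S)-2-{[4-(benzyloxy)-3-methoxyphenyl]acetyl}-3-chloro-2-hydroxy-3-[3,4,5-tris(benzyloxy)phenyl]propanoate
Product: 11 benzyl (1S,2S)-7-(benzyloxy)-2-hydroxy-6-methoxy-3-oxo-1-[3,4,5-tris(benzyloxy)phenyl]-1,2,3,4-tetrahydronaphthalene-2-carboxylate
Conditions: AgOTf (1.2 equiv), 2,6-di-tert-butyl-4-methylpyridine (1.5 equiv), CH2Cl2/HFIP 4:1, −40 → 0 °C
Reagents that add atoms: none
Why: Intramolecular Friedel–Crafts alkylation through the silver-generated benzylic cation (stabilised by the para-benzyloxy group), with ring A attacking para to OMe; a chair-like transition state with ring C and the ester both pseudo-equatorial and the small OH pseudo-axial is expected to give (1S), and because the chloride centre is erased on ionisation any C3 epimer of 10 converges while C2 is untouched.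

Step 7
Reactants: 11 benzyl (1S,2S)-7-(benzyloxy)-2-hydroxy-6-methoxy-3-oxo-1-[3,4,5-tris(benzyloxy)phenyl]-1,2,3,4-tetrahydronaphthalene-2-carboxylate
Product: 12 benzyl (1S,2S)-7-(benzyloxy)-2-hydroxy-6-methoxy-3-methylidene-1-[3,4,5-tris(benzyloxy)phenyl]-1,2,3,4-tetrahydronaphthalene-2-carboxylate
Conditions: Zn, CH2Br2, TiCl4 (reagent aged in THF at 5 °C), CH2Cl2, 0 → 23 °C
Reagents that add atoms: dibromomethane, BrCBr
Why: Takai–Lombardo methylenation, whose non-basic zinc/titanium methylene reagent converts enolisable, hydroxylated ketones into alkenes without enolisation and leaves the ester alone; no stereocentre is touched.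

Step 8
Reactants: 12 benzyl (1S,2S)-7-(benzyloxy)-2-hydroxy-6-methoxy-3-methylidene-1-[3,4,5-tris(benzyloxy)phenyl]-1,2,3,4-tetrahydronaphthalene-2-carboxylate
Product: 13 benzyl (1S,2S,3R)-7-(benzyloxy)-2,3-dihydroxy-3-(hydroxymethyl)-6-methoxy-1-[3,4,5-tris(benzyloxy)phenyl]-1,2,3,4-tetrahydronaphthalene-2-carboxylate
Conditions: OsO4 (5 mol %), N-methylmorpholine N-oxide (2 equiv), THF/t-BuOH/H2O 4:1:1, 23 °C
Reagents that add atoms: N-methylmorpholine N-oxide, C[N+]1([O-])CCOCC1; water, O (both oxygen atoms are relayed through catalytic OsO4, O=[Os](=O)(=O)=O)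
Why: Upjohn dihydroxylation of the exocyclic alkene from the face opposite the pseudo-axial allylic C2–OH and the C1 aryl (Kishi's empirical rule for allylic alcohols), which puts the new C3–OH trans to the C2–OH and the CH2OH pseudo-equatorial, giving (3R).

Step 9
Reactants: 13 benzyl (1S,2S,3R)-7-(benzyloxy)-2,3-dihydroxy-3-(hydroxymethyl)-6-methoxy-1-[3,4,5-tris(benzyloxy)phenyl]-1,2,3,4-tetrahydronaphthalene-2-carboxylate
Product: 14 (1S,2S,3R)-2,3,7-trihydroxy-3-(hydroxymethyl)-6-methoxy-1-(3,4,5-trihydroxyphenyl)-1,2,3,4-tetrahydronaphthalene-2-carboxylic acid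
Conditions: H2 (1 atm), Pd/C (10 wt %), MeOH/EtOAc 1:1, 23 °C; filtered and concentrated under argon
Reagents that add atoms: none
Why: Catalytic hydrogenolysis removes the four aryl benzyl ethers and the benzyl ester in one operation under neutral conditions that spare the methyl ether, the tertiary alcohols and all three stereocentres; the air-sensitive pyrogallol is handled under argon.

## Compound list

1 | dichloroacetyl chloride | ClC(Cl)C(Cl)=O | starting material
2 | benzyl 2,2-dichloroacetate | ClC(Cl)C(=O)OCc1ccccc1 | intermediate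
3 | 3,4,5-tris(benzyloxy)benzaldehyde | O=Cc1cc(OCc2ccccc2)c(OCc2ccccc2)c(OCc2ccccc2)c1 | starting material
4 | benzyl 2-chloro-3-[3,4,5-tris(benzyloxy)phenyl]oxirane-2-carboxylate (racemic, diastereomer mixture) | O=C(OCc1ccccc1)C1(Cl)OC1c1cc(OCc2ccccc2)c(OCc2ccccc2)c(OCc2ccccc2)c1 | intermediate (not isolated)
5 | benzyl 3-chloro-2-oxo-3-[3,4,5-tris(benzyloxy)phenyl]propanoate (racemic) | O=C(OCc1ccccc1)C(=O)C(Cl)c1cc(OCc2ccccc2)c(OCc2ccccc2)c(OCc2ccccc2)c1 | intermediate
6 | eugenol, 2-methoxy-4-(prop-2-en-1-yl)phenol | COc1cc(CC=C)ccc1O | starting material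
7 | 1-(benzyloxy)-2-methoxy-4-(prop-2-en-1-yl)benzene | COc1cc(CC=C)ccc1OCc1ccccc1 | intermediate
8 | 3-{[4-(benzyloxy)-3-methoxyphenyl]methyl}-1,2,4-trioxolane | COc1cc(CC2OCOO2)ccc1OCc1ccccc1 | intermediate (not isolated)
9 | 2-[4-(benzyloxy)-3-methoxyphenyl]acetaldehyde | COc1cc(CC=O)ccc1OCc1ccccc1 | intermediate
10 | benzyl (2S,3S)-2-{[4-(benzyloxy)-3-methoxyphenyl]acetyl}-3-chloro-2-hydroxy-3-[3,4,5-tris(benzyloxy)phenyl]propanoate | COc1cc(CC(=O)[C@](O)(C(=O)OCc2ccccc2)[C@@H](Cl)c2cc(OCc3ccccc3)c(OCc3ccccc3)c(OCc3ccccc3)c2)ccc1OCc1ccccc1 | intermediate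
11 | benzyl (1S,2S)-7-(benzyloxy)-2-hydroxy-6-methoxy-3-oxo-1-[3,4,5-tris(benzyloxy)phenyl]-1,2,3,4-tetrahydronaphthalene-2-carboxylate | COc1cc2c(cc1OCc1ccccc1)[C@H](c1cc(OCc3ccccc3)c(OCc3ccccc3)c(OCc3ccccc3)c1)[C@@](O)(C(=O)OCc1ccccc1)C(=O)C2 | intermediate
12 | benzyl (1S,2S)-7-(benzyloxy)-2-hydroxy-6-methoxy-3-methylidene-1-[3,4,5-tris(benzyloxy)phenyl]-1,2,3,4-tetrahydronaphthalene-2-carboxylate | COc1cc2c(cc1OCc1ccccc1)[C@H](c1cc(OCc3ccccc3)c(OCc3ccccc3)c(OCc3ccccc3)c1)[C@@](O)(C(=O)OCc1ccccc1)C(=C)C2 | intermediate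
13 | benzyl (1S,2S,3R)-7-(benzyloxy)-2,3-dihydroxy-3-(hydroxymethyl)-6-methoxy-1-[3,4,5-tris(benzyloxy)phenyl]-1,2,3,4-tetrahydronaphthalene-2-carboxylate | COc1cc2c(cc1OCc1ccccc1)[C@H](c1cc(OCc3ccccc3)c(OCc3ccccc3)c(OCc3ccccc3)c1)[C@@](O)(C(=O)OCc1ccccc1)[C@](O)(CO)C2 | intermediate
14 | (1S,2S,3R)-2,3,7-trihydroxy-3-(hydroxymethyl)-6-methoxy-1-(3,4,5-trihydroxyphenyl)-1,2,3,4-tetrahydronaphthalene-2-carboxylic acid (CNP0174537.1) | COc1cc2c(cc1O)[C@H](c1cc(O)c(O)c(O)c1)[C@@](O)(C(=O)O)[C@](O)(CO)C2 | target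

## Step count and risks

Total step count: 9. Longest linear sequence: 7 (steps 1, 2, 5, 6, 7, 8, 9; the eugenol branch, steps 3, 4, 5 to 9, is equally long).

The three steps most likely to fail:

**Step 5 (cross-benzoin).** The arylacetaldehyde 9 can self-condense or homo-couple, and the enantioselectivity with this donor is untested. The fallback sets out from 9 and 3 and comes back at 11, replacing carbene catalysis by an asymmetric epoxidation. Roskamp homologation of 9 with benzyl diazoacetate (SnCl2 cat., CH2Cl2) gives benzyl 4-[4-(benzyloxy)-3-methoxyphenyl]-3-oxobutanoate F1. Knoevenagel condensation of F1 with 3 (piperidine/AcOH, toluene, water removal) gives benzyl 2-{[4-(benzyloxy)-3-methoxyphenyl]acetyl}-3-[3,4,5-tris(benzyloxy)phenyl]prop-2-enoate F2 as an E/Z mixture. Catalytic asymmetric nucleophilic epoxidation (cumene hydroperoxide, cinchona-alkaloid-derived catalyst, toluene, −20 °C) is stepwise and so convergent for both alkene isomers; it gives benzyl (2S,3S)-2-{[4-(benzyloxy)-3-methoxyphenyl]acetyl}-3-[3,4,5-tris(benzyloxy)phenyl]oxirane-2-carboxylate F3, with ring C trans to the ester. Epoxy-arene cyclisation (BF3·OEt2, CH2Cl2, −78 °C) with inversion at the benzylic carbon then gives 11.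

**Step 6 (Friedel–Crafts closure).** The C1 configuration rests on a conformational preference of the cation, and closure ortho to OMe or epoxide formation could compete. The fallback sets out from 5 and 7 and comes back at 11; it makes the C1–C8a bond first, where no stereochemistry is at stake, and sets C1 together with C2 in a catalyst-controlled ring closure. Intermolecular Friedel–Crafts alkylation of 7 with 5 (AgOTf, 2,6-di-tert-butyl-4-methylpyridine, CH2Cl2/HFIP) para to OMe gives racemic benzyl 3-[5-(benzyloxy)-4-methoxy-2-(prop-2-en-1-yl)phenyl]-2-oxo-3-[3,4,5-tris(benzyloxy)phenyl]propanoate F4. Ozonolysis (O3, CH2Cl2, −78 °C, then PPh3) runs through the ozonide benzyl 3-{5-(benzyloxy)-4-methoxy-2-[(1,2,4-trioxolan-3-yl)methyl]phenyl}-2-oxo-3-[3,4,5-tris(benzyloxy)phenyl]propanoate F5 to the keto ester aldehyde benzyl 3-[5-(benzyloxy)-4-methoxy-2-(2-oxoethyl)phenyl]-2-oxo-3-[3,4,5-tris(benzyloxy)phenyl]propanoate F6. The triazolium carbene of step 5, of whichever hand selects the ketone face required here, then closes ring B by an intramolecular cross-benzoin while the diarylmethine centre of F6 still racemises through its enol (dynamic kinetic resolution), giving 11.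

**Step 7 (methylenation).** The ketone is hindered, flanked by a quaternary carbinol, readily enolised, and could undergo α-ketol rearrangement under Lewis acid. The fallback sets out from 11 and comes back at 12, building the alkene by addition and elimination instead of carbonyl methylenation. Me3SiCH2Li with CeCl3 (THF, −78 °C), as the non-basic organocerium, adds to the ketone to give the β-hydroxysilane benzyl (1S,2S)-7-(benzyloxy)-2,3-dihydroxy-6-methoxy-3-[(trimethylsilyl)methyl]-1-[3,4,5-tris(benzyloxy)phenyl]-1,2,3,4-tetrahydronaphthalene-2-carboxylate F7; its C3 configuration is immaterial. Peterson elimination (KH, THF, 0 °C) gives 12.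

## Further compounds

F1 | step 5 | benzyl 4-[4-(benzyloxy)-3-methoxyphenyl]-3-oxobutanoate | COc1cc(CC(=O)CC(=O)OCc2ccccc2)ccc1OCc1ccccc1
F2 | step 5 | benzyl 2-{[4-(benzyloxy)-3-methoxyphenyl]acetyl}-3-[3,4,5-tris(benzyloxy)phenyl]prop-2-enoate (E/Z mixture) | COc1cc(CC(=O)C(=Cc2cc(OCc3ccccc3)c(OCc3ccccc3)c(OCc3ccccc3)c2)C(=O)OCc2ccccc2)ccc1OCc1ccccc1
F3 | step 5 | benzyl (2S,3S)-2-{[4-(benzyloxy)-3-methoxyphenyl]acetyl}-3-[3,4,5-tris(benzyloxy)phenyl]oxirane-2-carboxylate | O=C(OCc1ccccc1)[C@]2(C(=O)Cc1ccc(OCc3ccccc3)c(OC)c1)O[C@H]2c1cc(OCc3ccccc3)c(OCc3ccccc3)c(OCc3ccccc3)c1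
F4 | step 6 | benzyl 3-[5-(benzyloxy)-4-methoxy-2-(prop-2-en-1-yl)phenyl]-2-oxo-3-[3,4,5-tris(benzyloxy)phenyl]propanoate (racemic) | COc1cc(CC=C)c(cc1OCc1ccccc1)C(C(=O)C(=O)OCc1ccccc1)c1cc(OCc2ccccc2)c(OCc2ccccc2)c(OCc2ccccc2)c1
F5 | step 6 | benzyl 3-{5-(benzyloxy)-4-methoxy-2-[(1,2,4-trioxolan-3-yl)methyl]phenyl}-2-oxo-3-[3,4,5-tris(benzyloxy)phenyl]propanoate (not isolated) | COc1cc(CC2OCOO2)c(cc1OCc1ccccc1)C(C(=O)C(=O)OCc1ccccc1)c1cc(OCc2ccccc2)c(OCc2ccccc2)c(OCc2ccccc2)c1
F6 | step 6 | benzyl 3-[5-(benzyloxy)-4-methoxy-2-(2-oxoethyl)phenyl]-2-oxo-3-[3,4,5-tris(benzyloxy)phenyl]propanoate (racemic) | COc1cc(CC=O)c(cc1OCc1ccccc1)C(C(=O)C(=O)OCc1ccccc1)c1cc(OCc2ccccc2)c(OCc2ccccc2)c(OCc2ccccc2)c1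
F7 | step 7 | benzyl (1S,2S)-7-(benzyloxy)-2,3-dihydroxy-6-methoxy-3-[(trimethylsilyl)methyl]-1-[3,4,5-tris(benzyloxy)phenyl]-1,2,3,4-tetrahydronaphthalene-2-carboxylate (C3 configuration not defined) | COc1cc2c(cc1OCc1ccccc1)[C@H](c1cc(OCc3ccccc3)c(OCc3ccccc3)c(OCc3ccccc3)c1)[C@@](O)(C(=O)OCc1ccccc1)C(O)(C[Si](C)(C)C)C2
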